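## Retrosynthetic overview

1. Locants follow the target as a 5,6,7,8-tetrahydronaphthalene-2-carboxylic acid: ring A is the arene (CO2H on C2, OH on C3 and C4), ring B the saturated ring (CH3 on C5, side chain on C8); side-chain carbons are C1′–C7′, with C2′ on C8 and the ester oxygen on C7′.
2. The caffeate ester at O7′ is made last but one (carbodiimide coupling with MOM-protected caffeic acid 28); one acid step then removes four MOM groups and the tert-butyl ester.
3. Key disconnection: the C7–C8 bond of ring B together with the C2′–H bond, by CuH-catalysed hydroalkylative cyclisation of the (E)-aryl–CH=C(CH3)R alkene of 23 onto its primary C7 bromide. The enabling feature is that C8 is benzylic to C8a of ring A (so copper goes to C8), that C7 is reached through the C8a–C4a–C5–C6 tether, and that C8 and C2′ are a vicinal pair of C–H stereocentres that one syn addition across C8=C2′ can create.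
4. 23 comes from a Negishi union at C8a of aryl bromide 12 with (E)-alkenyl iodide 20; C5 is set on ring A by a chirality-transferring aromatic Claisen shift from O4 to C4a; C6′ comes from (S)-3-bromo-2-methylpropan-1-ol.
5. Ring order: ring A is bought (2,3-dihydroxybenzoic acid); ring B is the only ring formed, in step 15.

Key step: step 15

Assumption: the sense of induction of (R)-DTBM-SEGPHOS-ligated CuH on the alkene of 23 is taken to follow that of β-substituted styrenes; the enantiomeric ligand would be used if the cyclisation delivered the (8R,2′R) series.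

## Route

Step 1
Reactants: 1 2,3-dihydroxybenzoic acid
Product: 2 5-bromo-2,3-dihydroxybenzoic acid
Conditions: Br2 (1.05 equiv), AcOH, rt
Reagents that add atoms: bromine, BrBr
Why: Electrophilic aromatic bromination should go to C5, the one position that is para to a hydroxyl (C2–OH) and meta to the deactivating carboxyl group.

Step 2
Reactants: 2 5-bromo-2,3-dihydroxybenzoic acid
Product: 3 tert-butyl 5-bromo-2,3-dihydroxybenzoate
Conditions: Cl3CC(=NH)OtBu (2.5 equiv), THF/cyclohexane, rt
Reagents that add atoms: tert-butyl 2,2,2-trichloroacetimidate, CC(C)(C)OC(=N)C(Cl)(Cl)Cl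
Why: Imidate esterification needs no added catalyst for a carboxylic acid (the acid protonates the imidate), whereas the less acidic phenols should stay free.

Step 3
Reactants: 4 (3E)-pent-3-en-2-one
Product: 5 (2R,3E)-pent-3-en-2-ol
Conditions: (S)-2-methyl-CBS-oxazaborolidine (10 mol %), catecholborane (1.5 equiv), toluene, −78 °C; aq. NaOH work-up
Reagents that add atoms: none
Why: Corey–Bakshi–Shibata reduction: the (S)-oxazaborolidine should deliver hydride 1,2 to the enone with the propenyl group as the large substituent, giving the (R)-allylic alcohol.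

Step 4
Reactants: 3 tert-butyl 5-bromo-2,3-dihydroxybenzoate; 5 (2R,3E)-pent-3-en-2-ol
Product: 6 tert-butyl 5-bromo-2-hydroxy-3-{[(2S,3E)-pent-3-en-2-yl]oxy}benzoate
Conditions: PPh3, DIAD, THF, 0 °C → rt
Reagents that add atoms: none
Why: Mitsunobu etherification: the C3 hydroxyl should react because the C2 hydroxyl is held in a hydrogen bond to the ester carbonyl, and SN2 displacement of the oxyphosphonium inverts the carbinol centre to (S).

Step 5
Reactants: 6 tert-butyl 5-bromo-2-hydroxy-3-{[(2S,3E)-pent-3-en-2-yl]oxy}benzoate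
Product: 7 tert-butyl 5-bromo-2,3-dihydroxy-4-[(2R,3E)-pent-3-en-2-yl]benzoate
Conditions: PhNEt2, 150 °C, sealed tube
Reagents that add atoms: none
Why: Aromatic Claisen rearrangement: the [3,3] shift can only reach the free ortho carbon (benzoate C4), and a chair transition state with the carbinol methyl pseudo-equatorial should transfer the (S) ether centre to the (R) benzylic centre with an (E)-alkene, before enolisation restores the phenol.

Step 6
Reactants: 7 tert-butyl 5-bromo-2,3-dihydroxy-4-[(2R,3E)-pent-3-en-2-yl]benzoate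
Product: 8 tert-butyl 5-bromo-2,3-bis(methoxymethoxy)-4-[(2R,3E)-pent-3-en-2-yl]benzoate
Conditions: NaH (2.5 equiv), MOMCl (2.5 equiv), DMF, 0 °C → rt
Reagents that add atoms: chloromethyl methyl ether, COCCl
Why: Williamson-type O-alkylation of both phenoxides masks the catechol for the organometallic steps and allows one final acid deprotection.

Step 7
Reactants: 8 tert-butyl 5-bromo-2,3-bis(methoxymethoxy)-4-[(2R,3E)-pent-3-en-2-yl]benzoate
Product: 9 tert-butyl 5-bromo-4-[(2R)-but-3-en-2-yl]-2,3-bis(methoxymethoxy)benzoate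
Conditions: second-generation Hoveyda–Grubbs catalyst (5 mol %), ethylene (5 bar), toluene, 40 °C
Reagents that add atoms: ethylene, C=C
Why: Ethenolysis (cross-metathesis with excess ethylene) should trim the propenyl terminus to a vinyl group, driven by ethylene pressure and loss of propene, without touching the benzylic stereocentre.

Step 8
Reactants: 9 tert-butyl 5-bromo-4-[(2R)-but-3-en-2-yl]-2,3-bis(methoxymethoxy)benzoate
Product: 11 tert-butyl 5-bromo-4-[(2R)-4-hydroxybutan-2-yl]-2,3-bis(methoxymethoxy)benzoate, via alkylborane 10 (not isolated)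
Conditions: 9-BBN (1.5 equiv), THF, 0 °C → rt; then aq. NaOH, H2O2, 0 °C
Reagents that add atoms: hydrogen peroxide, OO
Why: Anti-Markovnikov hydroboration puts boron on the terminal carbon and oxidation with retention gives the primary alcohol; aryl bromide, ester and MOM ethers are inert.

Step 9
Reactants: 11 tert-butyl 5-bromo-4-[(2R)-4-hydroxybutan-2-yl]-2,3-bis(methoxymethoxy)benzoate
Product: 12 tert-butyl 5-bromo-4-[(2R)-4-bromobutan-2-yl]-2,3-bis(methoxymethoxy)benzoate
Conditions: CBr4, PPh3, 2,6-lutidine, CH2Cl2, 0 °C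
Reagents that add atoms: tetrabromomethane, BrC(Br)(Br)Br
Why: The Appel reaction converts the primary alcohol into the bromide under buffered, near-neutral conditions that the MOM ethers and the ester tolerate.

Step 10
Reactants: 13 (2S)-3-bromo-2-methylpropan-1-ol
Product: 14 [(2S)-3-bromo-2-methylpropoxy](tert-butyl)dimethylsilane
Conditions: TBSCl, imidazole, CH2Cl2, rt
Reagents that add atoms: tert-butyl(chloro)dimethylsilane, CC(C)(C)[Si](C)(C)Cl
Why: Standard silylation of a primary alcohol; the silyl ether carries O7′ through the organometallic steps.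

Step 11
Reactants: 14 [(2S)-3-bromo-2-methylpropoxy](tert-butyl)dimethylsilane; 15 (4-bromobut-1-yn-1-yl)trimethylsilane
Product: 17 tert-butyldimethyl{[(2R)-2-methyl-7-(trimethylsilyl)hept-6-yn-1-yl]oxy}silane, via Grignard reagent 16 (not isolated)
Conditions: 15, Mg, THF, 40 °C; then 14, Li2CuCl4 (3 mol %), NMP, THF, 0 °C → rt
Reagents that add atoms: none
Why: Copper-catalysed Kumada-type sp3–sp3 coupling of a primary alkyl bromide with an alkyl Grignard reagent; the stereocentre is not involved and its descriptor changes from S to R only through the CIP ranking.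

Step 12
Reactants: 17 tert-butyldimethyl{[(2R)-2-methyl-7-(trimethylsilyl)hept-6-yn-1-yl]oxy}silane
Product: 18 tert-butyldimethyl{[(2R)-2-methylhept-6-yn-1-yl]oxy}silane
Conditions: K2CO3, MeOH, rt
Reagents that add atoms: none
Why: Mild methanolysis cleaves the alkynyl C–Si bond while the alkyl silyl ether survives.

Step 13
Reactants: 18 tert-butyldimethyl{[(2R)-2-methylhept-6-yn-1-yl]oxy}silane
Product: 20 tert-butyl{[(2R,6E)-7-iodo-2,6-dimethylhept-6-en-1-yl]oxy}dimethylsilane, via alkenylalane 19 (not isolated)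
Conditions: AlMe3 (2.5 equiv), Cp2ZrCl2 (0.25 equiv), CH2Cl2, 0 °C → rt; then I2, THF, −30 °C → 0 °C
Reagents that add atoms: trimethylaluminium, C[Al](C)C; iodine, II
Why: Negishi carboalumination adds CH3 and Al syn across the terminal alkyne with Al on the terminal carbon, and iodinolysis with retention gives the (E)-2-methylalkenyl iodide.

Step 14
Reactants: 20 tert-butyl{[(2R,6E)-7-iodo-2,6-dimethylhept-6-en-1-yl]oxy}dimethylsilane; 12 tert-butyl 5-bromo-4-[(2R)-4-bromobutan-2-yl]-2,3-bis(methoxymethoxy)benzoate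
Product: 23 tert-butyl 4-[(2R)-4-bromobutan-2-yl]-5-[(1E,6R)-7-{[tert-butyl(dimethyl)silyl]oxy}-2,6-dimethylhept-1-en-1-yl]-2,3-bis(methoxymethoxy)benzoate, via alkenyllithium 21 (not isolated), via alkenylzinc chloride 22 (not isolated)
Conditions: 20, t-BuLi (2.0 equiv), Et2O, −78 °C; ZnCl2, THF, −78 °C → rt; then 12, Pd(OAc)2 (5 mol %), SPhos (10 mol %), THF, 50 °C
Reagents that add atoms: none
Why: Negishi coupling: iodine–lithium exchange and transmetalation to zinc keep the (E)-geometry, and zerovalent palladium should insert into the aryl C–Br bond much faster than into the unactivated primary alkyl C–Br bond.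

Step 15
Reactants: 23 tert-butyl 4-[(2R)-4-bromobutan-2-yl]-5-[(1E,6R)-7-{[tert-butyl(dimethyl)silyl]oxy}-2,6-dimethylhept-1-en-1-yl]-2,3-bis(methoxymethoxy)benzoate
Product: 24 tert-butyl (5R,8S)-8-[(2S,6R)-7-{[tert-butyl(dimethyl)silyl]oxy}-6-methylheptan-2-yl]-3,4-bis(methoxymethoxy)-5-methyl-5,6,7,8-tetrahydronaphthalene-2-carboxylate
Conditions: Cu(OAc)2 (10 mol %), (R)-DTBM-SEGPHOS (11 mol %), (MeO)2MeSiH (3 equiv), LiOMe (3 equiv), THF, rt → 40 °C
Reagents that add atoms: none
Why: Proposed new method: the bisphosphine-ligated CuH formed from Cu(OAc)2 and the silane should add syn across the (E)-C8=C2′ alkene of 23, H going to the disubstituted C2′ and Cu to the benzylic C8, and the benzylic alkylcopper should then substitute the primary bromide at C7 through oxidative addition to trivalent copper and reductive elimination with retention at C8, after which LiOMe and the silane turn the copper bromide back into CuH. The closest known reaction type is the CuH-catalysed enantioselective intramolecular hydroalkylation of bromide-tethered β-monosubstituted styrenes, which gives indanes, cyclobutanes, cyclopentanes and six-membered heterocycles; new here are the β,β-disubstituted (trisubstituted) vinylarene and the all-carbon six-membered ring. Ring B closes in the 6-exo-tet mode, C8 attacking C7 across the C8a–C4a–C5–C6 tether. C8 is controlled by the ligand, which chooses the alkene face that receives copper, and C2′ is controlled by the (E)-geometry of the alkene, because H arrives on the same face, so that net syn addition of H and C7 gives the (8S,2′S) pair. The step needs copper at C8 and not at C2′, which the aryl group on C8 and the lower substitution of C8 both secure; it needs hydrocupration to outrun direct reduction of the C–Br bond, which the unactivated primary bromide and the absence of other reducible groups favour; and it needs catalyst control over the remote C5 centre, which lies four bonds from the alkene and should exert little bias. The tert-butyl ester, the MOM ethers and the silyl ether should be inert to CuH and LiOMe at this temperature.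

Step 16
Reactants: 24 tert-butyl (5R,8S)-8-[(2S,6R)-7-{[tert-butyl(dimethyl)silyl]oxy}-6-methylheptan-2-yl]-3,4-bis(methoxymethoxy)-5-methyl-5,6,7,8-tetrahydronaphthalene-2-carboxylate
Product: 25 tert-butyl (5R,8S)-8-[(2S,6R)-7-hydroxy-6-methylheptan-2-yl]-3,4-bis(methoxymethoxy)-5-methyl-5,6,7,8-tetrahydronaphthalene-2-carboxylate
Conditions: Bu4NF, THF, 0 °C → rt
Reagents that add atoms: none
Why: Fluoride cleaves the alkyl silyl ether selectively; MOM ethers and the tert-butyl ester are stable to it.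

Step 17
Reactants: 26 caffeic acid, (2E)-3-(3,4-dihydroxyphenyl)prop-2-enoic acid
Product: 28 (2E)-3-[3,4-bis(methoxymethoxy)phenyl]prop-2-enoic acid, via MOM ester 27 (not isolated)
Conditions: MOMCl (3.6 equiv), iPr2NEt, CH2Cl2, 0 °C → rt; then LiOH, THF/H2O, rt; dilute HCl to pH 4 at 0 °C
Reagents that add atoms: chloromethyl methyl ether, COCCl
Why: Exhaustive methoxymethylation followed by saponification of the labile MOM ester leaves both phenols protected and frees the acid, with the (E)-alkene untouched.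

Step 18
Reactants: 25 tert-butyl (5R,8S)-8-[(2S,6R)-7-hydroxy-6-methylheptan-2-yl]-3,4-bis(methoxymethoxy)-5-methyl-5,6,7,8-tetrahydronaphthalene-2-carboxylate; 28 (2E)-3-[3,4-bis(methoxymethoxy)phenyl]prop-2-enoic acid
Product: 29 tert-butyl (5R,8S)-8-[(2S,6R)-7-({(2E)-3-[3,4-bis(methoxymethoxy)phenyl]prop-2-enoyl}oxy)-6-methylheptan-2-yl]-3,4-bis(methoxymethoxy)-5-methyl-5,6,7,8-tetrahydronaphthalene-2-carboxylate
Conditions: EDC·HCl, DMAP (cat.), CH2Cl2, rt
Reagents that add atoms: none
Why: Steglich-type carbodiimide esterification joins the only free alcohol with the only free carboxylic acid; no stereocentre is involved.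

Step 19
Reactants: 29 tert-butyl (5R,8S)-8-[(2S,6R)-7-({(2E)-3-[3,4-bis(methoxymethoxy)phenyl]prop-2-enoyl}oxy)-6-methylheptan-2-yl]-3,4-bis(methoxymethoxy)-5-methyl-5,6,7,8-tetrahydronaphthalene-2-carboxylate
Product: 30 (5R,8S)-8-[(2S,6R)-7-{[(2E)-3-(3,4-dihydroxyphenyl)prop-2-enoyl]oxy}-6-methylheptan-2-yl]-3,4-dihydroxy-5-methyl-5,6,7,8-tetrahydronaphthalene-2-carboxylic acid (CNP0492979.1)
Conditions: CF3CO2H/CH2Cl2 (1:4), H2O (10 equiv), 0 °C → rt
Reagents that add atoms: none
Why: Acidolysis should remove the four MOM acetals and the tert-butyl ester in one operation, under conditions to which the cinnamate ester, its (E)-alkene and the four stereocentres are stable.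

## Compound list

1 | 2,3-dihydroxybenzoic acid | OC(=O)c1cccc(O)c1O | starting material
2 | 5-bromo-2,3-dihydroxybenzoic acid | OC(=O)c1cc(Br)cc(O)c1O | intermediate
3 | tert-butyl 5-bromo-2,3-dihydroxybenzoate | CC(C)(C)OC(=O)c1cc(Br)cc(O)c1O | intermediate
4 | (3E)-pent-3-en-2-one | C/C=C/C(C)=O | starting material
5 | (2R,3E)-pent-3-en-2-ol | C/C=C/[C@@H](C)O | intermediate
6 | tert-butyl 5-bromo-2-hydroxy-3-{[(2S,3E)-pent-3-en-2-yl]oxy}benzoate | CC(C)(C)OC(=O)c1cc(Br)cc(O[C@@H](C)/C=C/C)c1O | intermediate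
7 | tert-butyl 5-bromo-2,3-dihydroxy-4-[(2R,3E)-pent-3-en-2-yl]benzoate | CC(C)(C)OC(=O)c1cc(Br)c([C@H](C)/C=C/C)c(O)c1O | intermediate
8 | tert-butyl 5-bromo-2,3-bis(methoxymethoxy)-4-[(2R,3E)-pent-3-en-2-yl]benzoate | CC(C)(C)OC(=O)c1cc(Br)c([C@H](C)/C=C/C)c(OCOC)c1OCOC | intermediate
9 | tert-butyl 5-bromo-4-[(2R)-but-3-en-2-yl]-2,3-bis(methoxymethoxy)benzoate | CC(C)(C)OC(=O)c1cc(Br)c([C@H](C)C=C)c(OCOC)c1OCOC | intermediate
10 | tert-butyl 4-[(2R)-4-(9-borabicyclo[3.3.1]nonan-9-yl)butan-2-yl]-5-bromo-2,3-bis(methoxymethoxy)benzoate | CC(C)(C)OC(=O)c1cc(Br)c([C@H](C)CCB2C3CCCC2CCC3)c(OCOC)c1OCOC | intermediate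
11 | tert-butyl 5-bromo-4-[(2R)-4-hydroxybutan-2-yl]-2,3-bis(methoxymethoxy)benzoate | CC(C)(C)OC(=O)c1cc(Br)c([C@H](C)CCO)c(OCOC)c1OCOC | intermediate
12 | tert-butyl 5-bromo-4-[(2R)-4-bromobutan-2-yl]-2,3-bis(methoxymethoxy)benzoate | CC(C)(C)OC(=O)c1cc(Br)c([C@H](C)CCBr)c(OCOC)c1OCOC | intermediate
13 | (2S)-3-bromo-2-methylpropan-1-ol | OC[C@H](C)CBr | starting material
14 | [(2S)-3-bromo-2-methylpropoxy](tert-butyl)dimethylsilane | CC(C)(C)[Si](C)(C)OC[C@H](C)CBr | intermediate
15 | (4-bromobut-1-yn-1-yl)trimethylsilane | C[Si](C)(C)C#CCCBr | starting material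
16 | [4-(trimethylsilyl)but-3-yn-1-yl]magnesium bromide | C[Si](C)(C)C#CCC[Mg]Br | intermediate
17 | tert-butyldimethyl{[(2R)-2-methyl-7-(trimethylsilyl)hept-6-yn-1-yl]oxy}silane | CC(C)(C)[Si](C)(C)OC[C@H](C)CCCC#C[Si](C)(C)C | intermediate
18 | tert-butyldimethyl{[(2R)-2-methylhept-6-yn-1-yl]oxy}silane | CC(C)(C)[Si](C)(C)OC[C@H](C)CCCC#C | intermediate
19 | [(1E,6R)-7-{[tert-butyl(dimethyl)silyl]oxy}-2,6-dimethylhept-1-en-1-yl]dimethylalumane | CC(C)(C)[Si](C)(C)OC[C@H](C)CCC/C(C)=C/[Al](C)C | intermediate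
20 | tert-butyl{[(2R,6E)-7-iodo-2,6-dimethylhept-6-en-1-yl]oxy}dimethylsilane | CC(C)(C)[Si](C)(C)OC[C@H](C)CCC/C(C)=C/I | intermediate
21 | [(1E,6R)-7-{[tert-butyl(dimethyl)silyl]oxy}-2,6-dimethylhept-1-en-1-yl]lithium | CC(C)(C)[Si](C)(C)OC[C@H](C)CCC/C(C)=C/[Li] | intermediate
22 | [(1E,6R)-7-{[tert-butyl(dimethyl)silyl]oxy}-2,6-dimethylhept-1-en-1-yl]zinc chloride | CC(C)(C)[Si](C)(C)OC[C@H](C)CCC/C(C)=C/[Zn]Cl | intermediate
23 | tert-butyl 4-[(2R)-4-bromobutan-2-yl]-5-[(1E,6R)-7-{[tert-butyl(dimethyl)silyl]oxy}-2,6-dimethylhept-1-en-1-yl]-2,3-bis(methoxymethoxy)benzoate | CC(C)(C)OC(=O)c1cc(/C=C(C)/CCC[C@@H](C)CO[Si](C)(C)C(C)(C)C)c([C@H](C)CCBr)c(OCOC)c1OCOC | intermediate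
24 | tert-butyl (5R,8S)-8-[(2S,6R)-7-{[tert-butyl(dimethyl)silyl]oxy}-6-methylheptan-2-yl]-3,4-bis(methoxymethoxy)-5-methyl-5,6,7,8-tetrahydronaphthalene-2-carboxylate | C[C@H](CCC[C@H](C)[C@@H]1CC[C@@H](C)c2c1cc(C(=O)OC(C)(C)C)c(OCOC)c2OCOC)CO[Si](C)(C)C(C)(C)C | intermediate
25 | tert-butyl (5R,8S)-8-[(2S,6R)-7-hydroxy-6-methylheptan-2-yl]-3,4-bis(methoxymethoxy)-5-methyl-5,6,7,8-tetrahydronaphthalene-2-carboxylate | C[C@H](CCC[C@H](C)[C@@H]1CC[C@@H](C)c2c1cc(C(=O)OC(C)(C)C)c(OCOC)c2OCOC)CO | intermediate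
26 | caffeic acid, (2E)-3-(3,4-dihydroxyphenyl)prop-2-enoic acid | OC(=O)/C=C/c1ccc(O)c(O)c1 | starting material
27 | methoxymethyl (2E)-3-[3,4-bis(methoxymethoxy)phenyl]prop-2-enoate | COCOC(=O)/C=C/c1ccc(OCOC)c(OCOC)c1 | intermediate
28 | (2E)-3-[3,4-bis(methoxymethoxy)phenyl]prop-2-enoic acid | OC(=O)/C=C/c1ccc(OCOC)c(OCOC)c1 | intermediate
29 | tert-butyl (5R,8S)-8-[(2S,6R)-7-({(2E)-3-[3,4-bis(methoxymethoxy)phenyl]prop-2-enoyl}oxy)-6-methylheptan-2-yl]-3,4-bis(methoxymethoxy)-5-methyl-5,6,7,8-tetrahydronaphthalene-2-carboxylate | C[C@H](CCC[C@H](C)[C@@H]1CC[C@@H](C)c2c1cc(C(=O)OC(C)(C)C)c(OCOC)c2OCOC)COC(=O)/C=C/c1ccc(OCOC)c(OCOC)c1 | intermediate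
30 | (5R,8S)-8-[(2S,6R)-7-{[(2E)-3-(3,4-dihydroxyphenyl)prop-2-enoyl]oxy}-6-methylheptan-2-yl]-3,4-dihydroxy-5-methyl-5,6,7,8-tetrahydronaphthalene-2-carboxylic acid (CNP0492979.1) | C[C@H](CCC[C@H](C)[C@@H]1CC[C@@H](C)c2c1cc(C(=O)O)c(O)c2O)COC(=O)/C=C/c1ccc(O)c(O)c1 | target

## Step count and risks

Total step count: 19. Longest linear sequence: 13 steps (steps 1, 2, 4, 5, 6, 7, 8, 9, 14, 15, 16, 18, 19, from 2,3-dihydroxybenzoic acid).

**1. Step 15 (Proposed new method).** What may go wrong:
- hydrocupration of the hindered, trisubstituted and ortho-substituted vinylarene may be slow, so that direct reduction of the C–Br bond or simple protonation of the benzylic copper competes;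
- facial selection may be incomplete, or the benzylic copper may lose configuration before ring closure;
- substitution at copper may go with inversion instead of retention, which would pair C8 and C2′ wrongly.

Fallback with known chemistry, setting out from 11 (with alkyne 18) and coming back at 24: alcohol 11 would be oxidised with Dess–Martin periodinane to tert-butyl 5-bromo-2,3-bis(methoxymethoxy)-4-[(2R)-4-oxobutan-2-yl]benzoate F1. Wittig methylenation (Ph3P=CH2, THF, −78 °C → 0 °C) would give tert-butyl 5-bromo-2,3-bis(methoxymethoxy)-4-[(2R)-pent-4-en-2-yl]benzoate F2. Sonogashira coupling of F2 with 18 (PdCl2(PPh3)2, CuI, Et3N, 70 °C) would give the enyne tert-butyl 5-[(6R)-7-{[tert-butyl(dimethyl)silyl]oxy}-6-methylhept-1-yn-1-yl]-2,3-bis(methoxymethoxy)-4-[(2R)-pent-4-en-2-yl]benzoate F3. Ring-closing enyne metathesis (second-generation Grubbs catalyst, ethylene, toluene, 80 °C) would close ring B at the same C7–C8 bond, now as C7=C8, and give the diene tert-butyl (5R)-8-[(6R)-7-{[tert-butyl(dimethyl)silyl]oxy}-6-methylhept-1-en-2-yl]-3,4-bis(methoxymethoxy)-5-methyl-5,6-dihydronaphthalene-2-carboxylate F4, whose exocyclic CH2 is the future C1′ methyl. Hydrogenation of both C=C bonds with a cationic iridium phosphine–oxazoline catalyst ([Ir(cod)(L*)]BArF, H2, CH2Cl2) would then give 24. C8 and C2′ would rest on catalyst control in this last step, so separation from diastereomers has to be expected.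

**2. Step 5.** What may go wrong:
- fragmentation of the secondary allyl aryl ether to the phenol and penta-1,3-diene;
- ionisation with erosion of the chirality transfer;
- abnormal Claisen isomerisation of the side chain on prolonged heating;
- thermal loss of the tert-butyl ester.

Fallback, setting out from 3 and coming back at 9 (steps 4 to 7 are bypassed): magnesium-mediated ortho-formylation of 3 (MgCl2, Et3N, paraformaldehyde, MeCN, reflux) at the only free ortho position of a phenol would give tert-butyl 5-bromo-4-formyl-2,3-dihydroxybenzoate F5. Bis-methoxymethylation (NaH, MOMCl, DMF) would give tert-butyl 5-bromo-4-formyl-2,3-bis(methoxymethoxy)benzoate F6. Wittig methylenation would give the styrene tert-butyl 5-bromo-4-ethenyl-2,3-bis(methoxymethoxy)benzoate F7. Nickel-catalysed asymmetric hydrovinylation (ethylene 1 bar, [(η3-C3H5)NiBr]2, a chiral phosphoramidite, NaB[3,5-(CF3)2C6H3]4, CH2Cl2, −70 °C) would add H and vinyl across the styrene in the branched sense, set the benzylic centre under ligand control and give 9.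

**3. Step 7.** What may go wrong:
- incomplete ethenolysis of the hindered, allylically branched internal alkene;
- catalyst decay to ruthenium hydrides that move the double bond into conjugation with ring A and so erase the benzylic stereocentre.

Fallback, setting out from 8 and coming back at 11 (steps 7 and 8 are bypassed): ozonolysis of 8 (O3, CH2Cl2/MeOH, −78 °C) would give tert-butyl 5-bromo-2,3-bis(methoxymethoxy)-4-[(2S)-1-oxopropan-2-yl]benzoate F8, which would be reduced in the same flask with NaBH4, before the α-aryl aldehyde can epimerise, to tert-butyl 5-bromo-4-[(2S)-1-hydroxypropan-2-yl]-2,3-bis(methoxymethoxy)benzoate F9. Iodination (I2, PPh3, imidazole, CH2Cl2) would give tert-butyl 5-bromo-4-[(2S)-1-iodopropan-2-yl]-2,3-bis(methoxymethoxy)benzoate F10. Copper-catalysed coupling with the hydroxymethyl-anion equivalent iPrOMe2SiCH2MgCl (CuI cat., THF, 0 °C) would give tert-butyl 5-bromo-4-{(2R)-4-[dimethyl(propan-2-yloxy)silyl]butan-2-yl}-2,3-bis(methoxymethoxy)benzoate F11. Tamao–Fleming oxidation (KF, KHCO3, H2O2, THF/MeOH) would give 11.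

## Further compounds

F1 | step 15 | tert-butyl 5-bromo-2,3-bis(methoxymethoxy)-4-[(2R)-4-oxobutan-2-yl]benzoate | CC(C)(C)OC(=O)c1cc(Br)c([C@H](C)CC=O)c(OCOC)c1OCOC
F2 | step 15 | tert-butyl 5-bromo-2,3-bis(methoxymethoxy)-4-[(2R)-pent-4-en-2-yl]benzoate | CC(C)(C)OC(=O)c1cc(Br)c([C@H](C)CC=C)c(OCOC)c1OCOC
F3 | step 15 | tert-butyl 5-[(6R)-7-{[tert-butyl(dimethyl)silyl]oxy}-6-methylhept-1-yn-1-yl]-2,3-bis(methoxymethoxy)-4-[(2R)-pent-4-en-2-yl]benzoate | CC(C)(C)OC(=O)c1cc(C#CCCC[C@@H](C)CO[Si](C)(C)C(C)(C)C)c([C@H](C)CC=C)c(OCOC)c1OCOC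
F4 | step 15 | tert-butyl (5R)-8-[(6R)-7-{[tert-butyl(dimethyl)silyl]oxy}-6-methylhept-1-en-2-yl]-3,4-bis(methoxymethoxy)-5-methyl-5,6-dihydronaphthalene-2-carboxylate | CC(C)(C)OC(=O)c1cc2c(c(OCOC)c1OCOC)[C@H](C)CC=C2C(=C)CCC[C@@H](C)CO[Si](C)(C)C(C)(C)C
F5 | step 5 | tert-butyl 5-bromo-4-formyl-2,3-dihydroxybenzoate | CC(C)(C)OC(=O)c1cc(Br)c(C=O)c(O)c1O
F6 | step 5 | tert-butyl 5-bromo-4-formyl-2,3-bis(methoxymethoxy)benzoate | CC(C)(C)OC(=O)c1cc(Br)c(C=O)c(OCOC)c1OCOC
F7 | step 5 | tert-butyl 5-bromo-4-ethenyl-2,3-bis(methoxymethoxy)benzoate | CC(C)(C)OC(=O)c1cc(Br)c(C=C)c(OCOC)c1OCOC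
F8 | step 7 | tert-butyl 5-bromo-2,3-bis(methoxymethoxy)-4-[(2S)-1-oxopropan-2-yl]benzoate | CC(C)(C)OC(=O)c1cc(Br)c([C@H](C)C=O)c(OCOC)c1OCOC
F9 | step 7 | tert-butyl 5-bromo-4-[(2S)-1-hydroxypropan-2-yl]-2,3-bis(methoxymethoxy)benzoate | CC(C)(C)OC(=O)c1cc(Br)c([C@H](C)CO)c(OCOC)c1OCOC
F10 | step 7 | tert-butyl 5-bromo-4-[(2S)-1-iodopropan-2-yl]-2,3-bis(methoxymethoxy)benzoate | CC(C)(C)OC(=O)c1cc(Br)c([C@H](C)CI)c(OCOC)c1OCOC
F11 | step 7 | tert-butyl 5-bromo-4-{(2R)-4-[dimethyl(propan-2-yloxy)silyl]butan-2-yl}-2,3-bis(methoxymethoxy)benzoate | CC(C)(C)OC(=O)c1cc(Br)c([C@H](C)CC[Si](C)(C)OC(C)C)c(OCOC)c1OCOC
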